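**Retrosynthetic overview**
1. Ring numbering follows the name 5-methoxy-2-methyl-3-pentacosyl-1,4-benzoquinone: C1=O, C2–Me, C3–C25H51, C4=O, C5–OMe, C6–H. C4=O is added last, by para-oxidation of the phenol that carries C1–OH and C4–H.
2. Key cut: the six-membered ring is grown from a four-membered one. The meta pair C1–O/C5–OMe with C6–H between them maps onto a ketene carbonyl plus methoxyacetylene (C5, C6). The vicinal pair C2–Me/C3–alkyl next to C4–H maps onto C4/C3/C2 of a cyclobutenone whose carbonyl is C1.
3. One strain-driven thermal cascade (4π opening, [2+2], 4π opening, 6π closure) forms C1–C6 and C4–C5 and re-forms C1–C2. It also cleaves the cyclobutenone C1–C4 bond, which is absent from the target. The net result is alkyne insertion with all four substituents placed.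
4. The cyclobutenone comes from 3-ethoxy-4-methylcyclobutenone (methylketene + ethoxyacetylene, [2+2]) and C25H51MgCl (C22 + C3 copper coupling) by 1,2-addition and transposition.
5. Order of rings: cyclobutenone (step 2), transient second cyclobutenone and then the benzene ring (both step 5), quinone (step 6).

Key step: step 5

Remark on the chemistry: the target has no stereocentre and no stereogenic double bond, so it is achiral and the demand for a single enantiomer is met by any sample. The stereocentres of the four-membered-ring intermediates are racemic and vanish on aromatisation.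
Remark on the chemistry: the side chain of the SMILES is read as unbranched C25 (n-pentacosyl).

Step 1
Reactants: 1 1-bromodocosane; 2 1-bromo-3-chloropropane
Product: 4 1-chloropentacosane, via docosylmagnesium bromide 3 (not isolated)
Conditions: Mg, cat. I2, THF, 50 °C; then 2 (1.5 equiv), Li2CuCl4 (3 mol %), THF, 0 °C → rt
Reagents that add atoms: none
Why: In this copper-catalysed sp3–sp3 Grignard cross-coupling (Kochi type) the C–Br end of 2 should react far faster than the C–Cl end, so the chloride survives as the handle for step 3.

Step 2
Reactants: 5 propanoyl chloride; 6 ethoxyacetylene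
Product: 8 rac-3-ethoxy-4-methylcyclobut-2-en-1-one, via methylketene 7 (not isolated)
Conditions: Et3N (1.2 equiv), 6 (2 equiv, solution in hexanes), Et2O, slow addition of 5, 0 °C → rt
Reagents that add atoms: none
Why: In this ketene–ynol ether [2+2] cycloaddition the nucleophilic CH terminus of 6 bonds to the ketene carbonyl carbon, so only the 3-ethoxy-4-methyl regioisomer can form; slow addition into excess 6 should hold back ketene dimerisation, and the racemic C4 centre is erased in step 5.

Step 3
Reactants: 4 1-chloropentacosane; 8 rac-3-ethoxy-4-methylcyclobut-2-en-1-one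
Product: 11 rac-4-methyl-3-pentacosylcyclobut-2-en-1-one, via pentacosylmagnesium chloride 9 (not isolated), via tertiary cyclobutenol 10 (not isolated)
Conditions: 4, Mg, cat. I2, THF, reflux; warm solution added to 8, THF, −20 → 0 °C; then 1 M HCl, 0 °C → rt
Reagents that add atoms: water, O
Why: 1,2-Addition of the Grignard reagent to the vinylogous ester, then acid-induced allylic transposition with loss of ethanol (Stork–Danheiser-type enone transposition on a four-membered ring), should put the chain on C3, while the methyl-bearing carbon, bonded to both the old and the new carbonyl carbon, stays C4.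

Step 4
Reactants: 12 2-chloro-1,1-dimethoxyethane
Product: 14 methoxyacetylene, via sodium methoxyacetylide 13 (not isolated)
Conditions: NaNH2 (3.2 equiv), liq. NH3, −33 °C; NH3 evaporated; sat. aq NaCl, −20 °C; distilled (bp ca. 23 °C) into cold toluene
Reagents that add atoms: none
Why: This is the standard alkoxyacetylene synthesis from a chloroacetal: two base-induced eliminations (HCl, then MeOH), with deprotonation to the acetylide driving the sequence and the aqueous quench releasing the volatile ynol ether.

Step 5
Reactants: 11 rac-4-methyl-3-pentacosylcyclobut-2-en-1-one; 14 methoxyacetylene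
Product: 19 5-methoxy-2-methyl-3-pentacosylphenol, via vinylketene 15 (not isolated), via alkenylcyclobutenone 16 (not isolated), via dienylketene 17 (not isolated), via cyclohexadienone 18 (not isolated)
Conditions: 14 (3 equiv), toluene, sealed tube, 80 °C, then 150 °C
Reagents that add atoms: none
Why: Heating should open 11 by conrotatory 4π cleavage of its C(=O)–CH(Me) bond (strain release, methyl turning outward) to vinylketene 15, which 14 traps in a [2+2] cycloaddition in which the nucleophilic CH terminus bonds to the ketene carbonyl carbon (C1–C6) and the MeO-bearing carbon bonds to the ketene α-carbon (C4–C5). The new cyclobutenone 16 opens reversibly in a second 4π step that cleaves the C1–C4 bond, and only the dienylketene 17 with the ketene and the alkenyl arm cis on the central C=C can react further, so the equilibrium drains through it. 17 closes the six-membered ring by disrotatory 6π electrocyclisation (ketene carbon to the CHMe terminus, C1–C2), and dienone 18 tautomerises irreversibly to phenol 19. The closest known reaction type is the cyclobutenone–heteroalkyne (Danheiser) benzannulation, which is well precedented for resorcinol monoethers. No stereocentre is set, because the racemic centres of 11, 16 and 18 are all erased on aromatisation. The step needs only regioselectivity, which is secured by the polarity of the ynol ether and by the fixed C3/C4 positions of chain and methyl in 11; methoxyacetylene has no β-hydrogen, so it cannot decay by retro-ene loss of an alkene at 150 °C.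

Step 6
Reactants: 19 5-methoxy-2-methyl-3-pentacosylphenol
Product: 20 5-methoxy-2-methyl-3-pentacosylcyclohexa-2,5-diene-1,4-dione (target)
Conditions: (KSO3)2NO (3 equiv), KH2PO4 buffer, Aliquat 336 (cat.), CH2Cl2/H2O, rt
Reagents that add atoms: potassium nitrosodisulfonate (Fremy's salt), [O]N(S(=O)(=O)[O-])S(=O)(=O)[O-].[K+].[K+]
Why: In the Teuber oxidation the phenoxyl radical is captured by a second nitroxyl radical at the free para carbon C4, which is preferred over ortho C6, and loss of imidodisulfonate should give the p-quinone; phase transfer keeps the lipophilic substrate in solution.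

**Compound list**
1 | 1-bromodocosane | CCCCCCCCCCCCCCCCCCCCCCBr | starting material
2 | 1-bromo-3-chloropropane | ClCCCBr | starting material
3 | docosylmagnesium bromide | CCCCCCCCCCCCCCCCCCCCCC[Mg]Br | intermediate
4 | 1-chloropentacosane | CCCCCCCCCCCCCCCCCCCCCCCCCCl | intermediate
5 | propanoyl chloride | CCC(=O)Cl | starting material
6 | ethoxyacetylene | CCOC#C | starting material
7 | methylketene (prop-1-en-1-one) | CC=C=O | intermediate
8 | rac-3-ethoxy-4-methylcyclobut-2-en-1-one | CCOC1=CC(=O)C1C | intermediate
9 | pentacosylmagnesium chloride | CCCCCCCCCCCCCCCCCCCCCCCCC[Mg]Cl | intermediate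
10 | 3-ethoxy-4-methyl-1-pentacosylcyclobut-2-en-1-ol (racemic, mixture of diastereomers) | CCCCCCCCCCCCCCCCCCCCCCCCCC1(O)C=C(OCC)C1C | intermediate
11 | rac-4-methyl-3-pentacosylcyclobut-2-en-1-one | CCCCCCCCCCCCCCCCCCCCCCCCCC1=CC(=O)C1C | intermediate
12 | 2-chloro-1,1-dimethoxyethane | COC(CCl)OC | starting material
13 | sodium methoxyacetylide | COC#[C-].[Na+] | intermediate
14 | methoxyacetylene | COC#C | intermediate
15 | (3E)-3-pentacosylpenta-1,3-dien-1-one (vinylketene) | C/C=C(/C=C=O)CCCCCCCCCCCCCCCCCCCCCCCCC | intermediate
16 | rac-3-methoxy-4-[(2E)-octacos-2-en-3-yl]cyclobut-2-en-1-one | C/C=C(/C1C(=O)C=C1OC)CCCCCCCCCCCCCCCCCCCCCCCCC | intermediate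
17 | (3E,5E)-3-methoxy-5-pentacosylhepta-1,3,5-trien-1-one (dienylketene, ketene and alkenyl arm cis on C3=C4) | C(/C=C=O)(OC)=C/C(CCCCCCCCCCCCCCCCCCCCCCCCC)=C/C | intermediate
18 | rac-3-methoxy-6-methyl-5-pentacosylcyclohexa-2,4-dien-1-one | CCCCCCCCCCCCCCCCCCCCCCCCCC1=CC(OC)=CC(=O)C1C | intermediate
19 | 5-methoxy-2-methyl-3-pentacosylphenol | CCCCCCCCCCCCCCCCCCCCCCCCCc1cc(OC)cc(O)c1C | intermediate
20 | 5-methoxy-2-methyl-3-pentacosylcyclohexa-2,5-diene-1,4-dione (achiral) | CCCCCCCCCCCCCCCCCCCCCCCCCC1=C(C)C(=O)C=C(OC)C1=O | target

**Step count and risk**
Total steps: 6. Longest linear sequence: 4 steps (1 → 4 → 11 → 19 → 20; the branch 5/6 → 8 → 11 → 19 → 20 is of equal length).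

Steps most likely to fail:

Step 5. The cascade may stall through O-acylation of the phenol already formed by the vinylketene, through ketene dimerisation, or through polymerisation of the ynol ether. In the fallback the arene is bought instead of built. It sets out from 4 (as its Grignard reagent 9) and comes back at 19.
- Kumada–Corriu coupling of 9 with commercial 1-bromo-3,5-dimethoxybenzene (Pd(dppf)Cl2, THF, reflux) should give 1,3-dimethoxy-5-pentacosylbenzene F1.
- Vilsmeier–Haack formylation (POCl3, DMF), para to one methoxy group and ortho to the chain, should give 2,4-dimethoxy-6-pentacosylbenzaldehyde F2.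
- BCl3 (CH2Cl2, −78 → 0 °C) should cleave only the methoxy group chelated to the aldehyde, giving 2-hydroxy-4-methoxy-6-pentacosylbenzaldehyde F3.
- Ionic hydrogenation of the formyl group to methyl (Et3SiH, TFA) should then give 19.

Step 2. Dimerisation of the aldoketene may outrun the cycloaddition, and the small product may be lost on isolation. The fallback uses a traceless chlorine to tame the ketene. It sets out from 6 and comes back at 8.
- 2-Chloropropanoyl chloride and Et3N should generate the more electrophilic and less dimerisation-prone chloro(methyl)ketene F4.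
- F4 should add to 6 with the same polarity control to give 4-chloro-3-ethoxy-4-methylcyclobut-2-en-1-one F5.
- Reductive dechlorination (Zn, AcOH, TMEDA, EtOH) should give 8.

Step 3. The long-chain Grignard reagent may precipitate in the cold, or the magnesium cyclobutenolate may undergo oxyanion-accelerated ring opening before the acid quench. The fallback builds the four-membered ring directly on the chain and needs no organometallic addition. It sets out from 4 and comes back at 11.
- Alkylation of lithium acetylide–ethylenediamine (DMSO/THF, 40 °C) should give heptacos-1-yne F6.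
- N,N-Dimethylpropanamide with Tf2O and 2,4,6-collidine (1,2-dichloroethane, reflux) should give the keteniminium triflate F7.
- F7 should add to the terminal alkyne in a [2+2] cycloaddition, with the terminal carbon bonding to the iminium carbon, to give the cyclobuteniminium triflate F8.
- Aqueous hydrolysis of F8 should give 11.

**Further compounds**
F1 | step 5 | 1,3-dimethoxy-5-pentacosylbenzene | CCCCCCCCCCCCCCCCCCCCCCCCCc1cc(OC)cc(OC)c1
F2 | step 5 | 2,4-dimethoxy-6-pentacosylbenzaldehyde | CCCCCCCCCCCCCCCCCCCCCCCCCc1cc(OC)cc(OC)c1C=O
F3 | step 5 | 2-hydroxy-4-methoxy-6-pentacosylbenzaldehyde | CCCCCCCCCCCCCCCCCCCCCCCCCc1cc(OC)cc(O)c1C=O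
F4 | step 2 | chloro(methyl)ketene | CC(Cl)=C=O
F5 | step 2 | rac-4-chloro-3-ethoxy-4-methylcyclobut-2-en-1-one | CCOC1=CC(=O)C1(C)Cl
F6 | step 3 | heptacos-1-yne | CCCCCCCCCCCCCCCCCCCCCCCCCC#C
F7 | step 3 | N,N-dimethylprop-1-en-1-ylideneammonium triflate | CC=C=[N+](C)C.[O-]S(=O)(=O)C(F)(F)F
F8 | step 3 | rac-N,N-dimethyl-(4-methyl-3-pentacosylcyclobut-2-en-1-ylidene)ammonium triflate | CCCCCCCCCCCCCCCCCCCCCCCCCC1=CC(=[N+](C)C)C1C.[O-]S(=O)(=O)C(F)(F)F
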